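The numbers in the tables stem from a simulated flask for substances that don't exist, and the scatter is random.

Slowness is what I look for first: which step in these flasks takes time?

| flask | substrate | first nucleophile | second nucleophile | temperature | remark | time |
|---|---|---|---|---|---|---|
| elm | 0.20 M | 1.5 equiv | 2.5 equiv | 25 °C | run made earlier |  |
| ash | 0.20 M | 1.5 equiv | 5 equiv | 25 °C | run made earlier |  |
| Tuesday's | 0.20 M | 1.50 equiv | 2.50 equiv | 25 °C | everything together at the start | 5.0 min |
| Thursday's | 0.20 M (fed, over 4.0 min) | 1.50 equiv | 2.50 equiv |  | the addition at −5 °C, then warmed to 25 °C; the feed brings no volume worth counting | 5.0 min |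
| Monday's | 0.20 M (fed, over 4.0 min) | 1.50 equiv | 2.50 equiv | 25 °C | all else is in the flask from the start; the feed brings no volume worth counting | 5.0 min |
| Saturday's | 0.20 M (fed, over 25 s) | 1.50 equiv | 2.50 equiv | 25 °C | all else is in the flask from the start; the feed brings no volume worth counting | 5.0 min |

elm run (percent of the substrate charged)

| time / min | target / % |
|---|---|
| 0.417 | 17.4 |
| 1.00 | 17.9 |
| 2.00 | 17.4 |
| 5.00 | 17.7 |

ash run (percent of the substrate charged)

| time / s | target / % |
|---|---|
| 10.0 | 10.2 |
| 20.0 | 10.2 |
| 30.0 | 10.1 |

(scatter of a reading: 0.5 percentage points)

- what was read earlier has a scatter of 0.5 percentage points, one standard deviation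
- steps under discussion: substrate -> intermediate; first nucleophile + intermediate -> target; second nucleophile + intermediate -> other capture product; intermediate -> solvolysis product; intermediate -> decomposed reagent
- the earlier runs do not show what temperature does; that part of a forecast is a guess

- the flask with the highest amount of target, in percent of the substrate charged ("all alike" if they lie within 1.5 percentage points) (Tuesday's / Thursday's / Monday's / Saturday's / all alike)
- final target, as a percentage of the substrate charged, in Tuesday's
- final target, as a percentage of the substrate charged, in Thursday's
- final target, as a percentage of the substrate charged, in Monday's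
- final target, as a percentage of the substrate charged, in Saturday's

1. The ash target curve rises on average at 0.612 min⁻¹, as a fraction of the substrate charged, up to the first reading at 10.0 s, and its knee lies before that reading. The elm curve is level by its first reading, at 0.417 min. The levels are 17.6 % in elm and 10.2 % in ash.

2. I read each level as a share-out of the intermediate. Elm's level gives 4.68 lost parts: parts of intermediate going elsewhere per part of target, the inverse of a selectivity factor. Ash gives 8.84.

3. Going from 2.5 equiv to 5 equiv of second nucleophile adds 4.15 lost parts. Taking its share as proportional to its amount, it takes about that many in elm, and 0.530 remain for the paths without a nucleophile. Lost parts are rates divided by the rate of capture by first nucleophile, so with the temperature course and the second nucleophile held, I take them to go about as one over the amount of first nucleophile.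

4. In Monday's flask the feed of 4.0 min is far longer than that knee, so I draw a straight rise of 0.0440 min⁻¹, as a fraction of the charge, with its knee at the end of the feed. Saturday's knee comes at 25 s. I expect the level to stay at 17.6 % in the flasks at 25 °C. For Thursday's flask, the lost parts at −5 °C cannot be read from these runs.

5. The forecast says all alike: 17.6 % for Tuesday's, 17.6 % for Monday's, 17.6 % for Saturday's, and 17.6 % for Thursday's, with a range from 14 % to 21.5 %. Its ground is that “the yield is set by partitioning of the intermediate, not by time”.

6. The flask with the most target is Thursday's, at 24.0 %, above the top of that range. Tuesday's gives 17.7 %, Monday's 17.7 % and Saturday's 17.7 %.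

    substrate → intermediate (k = 0.966 s⁻¹, Ea = 73.0 kJ mol⁻¹)
    first nucleophile + intermediate → target (k = 9.08 L mol⁻¹ s⁻¹, Ea = 43.0 kJ mol⁻¹)
    second nucleophile + intermediate → other capture product (k = 23.3 L mol⁻¹ s⁻¹, Ea = 52.0 kJ mol⁻¹)
    intermediate → solvolysis product (k = 1.85 s⁻¹, Ea = 61.0 kJ mol⁻¹)
    intermediate → decomposed reagent (k = 0.0753 s⁻¹, Ea = 84.0 kJ mol⁻¹)
    (constants at 25 °C)

7. Thursday's level means 3.17 lost parts, fewer than elm's 4.68. At 2.46 min in Thursday's, second nucleophile uses the intermediate 2.7 times as fast as first nucleophile, below the 3.89 parts of other capture product per part of target that stand at the end of Tuesday's. A neighbour of Thursday's with 6.00 equiv of first nucleophile should have 0.792 lost parts, so 55.8 % target. The computed neighbour gives 55.2 %.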